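All runs are simulated for substances that don't exist, and the scatter is random.

The easy step came first: amber's last three readings of E were 43%, 49% and 47%, and with their scatter I could not say that E had stopped rising. So I took their mean, 46.3%, as a reading on the low side of the part of charged J that stands as dissolved E when no crystals form, the free share. Red passed this share, reading 67% at 60.0 s, so I read crystals D into red.

| setting | amber | red | delta | epsilon | zeta | eta | alpha | theta |
|---|---|---|---|---|---|---|---|---|
| J | 0.10 mM | 0.98 mM | 0.15 mM | 0.30 mM | 0.50 mM | 0.80 mM | 0.25 mM | 1.5 mM |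
| remark | run made earlier | run made earlier |  |  |  |  |  |  |
| time |  |  | 2.0 min | 2.0 min | 2.0 min | 2.0 min | 2.0 min | 2.0 min |

| run | time / s | E / % |
|---|---|---|
| amber | 12.0 | 28 |
| amber | 25.0 | 40 |
| amber | 40.0 | 43 |
| amber | 50.0 | 49 |
| amber | 60.0 | 47 |
| red | 10.0 | 25 |
| red | 15.0 | 33 |
| red | 30.0 | 50 |
| red | 40.0 | 60 |
| red | 60.0 | 67 |

(standard deviation of a reading: 1.5 percentage points)

- amounts and yields of E count D too
- given per volume of solution although it is solid: D
- what was read earlier has a scatter of 1.5 percentage points, one standard deviation
- on the list of suspects stand: J <-> L; D <-> E; J <-> E; E <-> Q; J <-> G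

- the flasks put in order of amount of E, in percent of the J charged, best first, at 2.0 min (delta / epsilon / zeta / eta / alpha / theta)
- the amount of E, in percent of the J charged of the flask you put first, at 2.0 min
- the amount of E, in percent of the J charged of the flask you put last, at 2.0 min

Two amounts mattered to me: the free level and the saturation c(E)sat. Their ratio is the supersaturation; above one, D forms and E, counted with D, can pass the free share.

free level = free share × charged c(J)

amber: 0.0463 mM; delta: 0.0695 mM; theta: 0.695 mM

Amber put c(E)sat above its own level. Red's last reading left 0.323 mM as not E, which at the free ratio goes with 0.279 mM of dissolved E, so I put c(E)sat below that. Delta's level lay inside this window. I therefore ranked the flasks by charge and put delta last, at the free share or above it.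

The forecast gave theta > eta > zeta > epsilon > alpha > delta, top 83% (78% to 87%) and low 48% (44% to 51%), holding that “delta, alpha and epsilon should all sit near 48%”.

The flasks gave theta > eta > zeta > epsilon > alpha > delta, top 81.7% and low 58.0%.

    J ⇌ L (K = 0.280, k = 0.0280 s⁻¹)
    D ⇌ E, rate k2*(cs2 - [E]) while solid is left; crystals form when [E] > cs2 (solubility = 0.0660 mM, k = 4.20 s⁻¹)
    J ⇌ E (K = 5.80, k = 0.0360 s⁻¹)
    E ⇌ Q (K = 0.350, k = 0.0420 s⁻¹)
    J ⇌ G (K = 2.30, k = 0.00680 s⁻¹)

Delta's free level, reckoned at 0.0695 mM, stood above c(E)sat of 0.066 mM, a ratio of 1.05. At 2.00 min delta held D 14.0%, counted within its E of 58.0%.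

In the neighbour flask, like theta but with 0.38 mM of J, the free level is 0.176 mM, a ratio of 2.67, so crystals are expected. Computed, that flask gives E 73.8%, with D 56.4% within it.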